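- Draw the line first.

common to all: electrophile 44 mM; gas 6.9 mM (held)

| flask | buffer base | buffer acid | scavenger | remark | time |
|---|---|---|---|---|---|
| cedar | 44 mM | 4.4 mM | 66 mM | the very flask that is asked about, followed so far |  |
| birch | 44 mM | 2.9 mM | 66 mM | run made earlier |  |
| flask | 44.0 mM | 4.40 mM | 66.0 mM |  | 10 min |

- cedar (time / min: electrophile / %, product / %): 0.333: 97.6, 0.1; 1.00: 97.9, 2.8; 2.00: 93.1, 6.6; 3.00: 90.0, 10.8; 4.00: 84.9, 16.1
- birch (time / min: electrophile / %, product / %): 0.333: 99.6, 0.6; 0.667: 97.6, 0.6; 1.00: 95.8, 1.8; 2.00: 93.7, 9.3; 4.00: 84.7, 14.8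

(readings scatter by 1 percentage point)

- part of the electrophile that has reacted at 10 min
- pH of the solution at 10 min

- at the start none of the gas is in solution
- the earlier runs do not show the pH; that part of a forecast is a guess

- Cedar and birch differ at 4.00 min by 1.3 percentage points of product, with a scatter of 1 point per reading, so their readings are pooled: mean product 2.30% at 1.00 min and 15.5% at 4.00 min.
- The bench rule reads a gas-fed flask as a straight line. The pooled gain gives 1.93 mM min⁻¹, the electrophile turned over per minute, called the feed (a zero-order rate).
- Carried from the reading at 4.00 min to 10 min, the feed gives 41.8% reacted.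
- The line's border is a ratio of electrophile left to feed: from the pooled reading at 4.00 min the rest lasts 19.3 min on the line, so the line reaches the whole charge at 23.3 min, and 10 min lies at 0.429 of that time.
- Going round once more, with the feed taken as proportional to the mean electrophile left, the first answer falls to 36.1%. That is the low end, and this reckoning commits to the line, as the readings show no slowing yet. They show no pH.
- The forecast stands lower than the line: 38% (30% to 47%) and pH 7.2 (5.8 to 8.6), with the remark “The pKa is unknown, so I guess a phosphate-like value near 7”.

    electrophile + nucleophile → acid + product + leaving group (k = 34.1 L mol⁻¹ min⁻¹)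
    protonated nucleophile ⇌ nucleophile + acid, settled at all times (K = 1.60 × 10⁻⁶ M)
    buffer acid ⇌ buffer base + acid, settled at all times (K = 1.30 × 10⁻¹⁰ M)
    gas ⇌ nucleophile, rate k4*(csat - [nucleophile]) (kL = 0.392 min⁻¹)
    nucleophile + leaving group ⇌ idle adduct, settled at all times (K = 230 L mol⁻¹)
    scavenger + leaving group → scavenged by-product (k = 621 L mol⁻¹ min⁻¹)

- The flask gives 42.3% at pH 9.93. From 4.0 min to 10 min it turned over 1.91 mM min⁻¹, against a feed of 1.93 mM min⁻¹. The same turnover in the neighbour flask with 26 mM of electrophile gives 70.7%, but that flask stands at 55.6%. This flask has not come to rest: 58% of its electrophile remains, 13.2 min of feed away, yet 94.8% is used at 30.0 min. At 100 min the flask reaches 100%, its scavenger goes from 71.9% to 33.3% of its own charge, and its buffer base from 57.7% to 0.374%.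

Readings and results are calculated from invented constants; noise was put on by code.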